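The target is the mono-methyl ester of a meso diacid. On the cyclobutane, C1 and C2 carry cis carboxyl carbons, C3 and C4 carry cis methyl and cis pyranone groups, and a latent mirror plane bisects the C1–C2 and C3–C4 bonds. Both halves are one monomer, (E)-3-(4-methoxy-5-methyl-6-oxopyran-2-yl)but-2-enoic acid, joined head-to-head as in the presumed biosynthesis. The cis-dicarboxyl unit serves as its own tether. The open symmetrical anhydride of the monomer undergoes a sensitised intramolecular [2+2] photocycloaddition that closes the cyclobutane and the five-membered anhydride ring together and sets all four stereocentres relatively. Quinidine-mediated methanolysis of this meso anhydride then fixes the absolute configuration.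

Key step: step 8

Assumption: the sense of the alkaloid-mediated opening is carried over from simple cis-cycloalkane-1,2-dicarboxylic anhydrides, where quinidine leaves the free acid on the ring carbon that corresponds spatially to C1 of the target; quinine would give the mirror image.

Step 1
Reactants: 1 butane-2,3-dione; 2 tert-butyl (triphenyl-λ5-phosphanylidene)acetate
Product: 3 tert-butyl (E)-3-methyl-4-oxopent-2-enoate
Conditions: 1 (3 equiv), 2 (1 equiv), CH2Cl2, 0 °C to rt
Reagents that add atoms: none
Why: Wittig olefination: the stabilised ylide attacks one carbonyl of the activated 1,2-diketone (used in excess to suppress double olefination) and, as usual for stabilised ylides, places the acetyl group trans to the ester, which sets the E geometry.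

Step 2
Reactants: 3 tert-butyl (E)-3-methyl-4-oxopent-2-enoate
Product: 4 tert-butyl (E)-3-methyl-4-[(trimethylsilyl)oxy]penta-2,4-dienoate
Conditions: TMSOTf (1.1 equiv), Et3N (1.5 equiv), Et2O, 0 °C
Reagents that add atoms: trimethylsilyl trifluoromethanesulfonate, C[Si](C)(C)OS(=O)(=O)C(F)(F)F
Why: Soft enolisation and O-silylation of a methyl ketone: only the acetyl CH3 offers an α-hydrogen, so a single cross-conjugated 2-silyloxydiene should form under conditions short and cold enough to spare the tert-butyl ester and the E-alkene.

Step 3
Reactants: 5 methylmalonic acid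
Product: 6 methylmalonyl dichloride
Conditions: SOCl2 (neat, excess), 50 °C; distillation
Reagents that add atoms: thionyl chloride, O=S(Cl)Cl
Why: Standard conversion of a carboxylic acid into its chloride with thionyl chloride, kept at moderate temperature so that the malonic acid does not decarboxylate.

Step 4
Reactants: 4 tert-butyl (E)-3-methyl-4-[(trimethylsilyl)oxy]penta-2,4-dienoate; 6 methylmalonyl dichloride
Product: 7 tert-butyl (E)-3-(4-hydroxy-5-methyl-6-oxo-6H-pyran-2-yl)but-2-enoate
Conditions: Et2O, −78 °C to rt
Reagents that add atoms: none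
Why: Effenberger-type 4-hydroxy-2-pyranone synthesis: the CH2 terminus of the silyl enol ether is C-acylated by one acyl chloride group and the former ketone oxygen is then O-acylated by the other, which closes the six-membered lactone and leaves the E-enoate side chain on the ring carbon next to oxygen.

Step 5
Reactants: 7 tert-butyl (E)-3-(4-hydroxy-5-methyl-6-oxo-6H-pyran-2-yl)but-2-enoate
Product: 8 tert-butyl (E)-3-(4-methoxy-5-methyl-6-oxo-6H-pyran-2-yl)but-2-enoate
Conditions: Me2SO4 (1.2 equiv), K2CO3 (1.5 equiv), acetone, reflux
Reagents that add atoms: dimethyl sulfate, COS(=O)(=O)OC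
Why: O-Alkylation of the vinylogous acid (Williamson type): the potassium salt of a 4-hydroxy-2-pyranone is methylated by the hard electrophile mainly at the C4 oxygen, giving the 4-methoxy-2-pyranone rather than the isomeric 2-methoxy-4-pyranone.

Step 6
Reactants: 8 tert-butyl (E)-3-(4-methoxy-5-methyl-6-oxo-6H-pyran-2-yl)but-2-enoate
Product: 9 (E)-3-(4-methoxy-5-methyl-6-oxo-6H-pyran-2-yl)but-2-enoic acid
Conditions: TFA/CH2Cl2 (1:4), rt
Reagents that add atoms: none
Why: Acidolysis of a tert-butyl ester (E1 loss of isobutene), to which the methoxypyranone and the conjugated E-alkene are inert, so that no hydroxide ever meets the lactone.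

Step 7
Reactants: 9 (E)-3-(4-methoxy-5-methyl-6-oxo-6H-pyran-2-yl)but-2-enoic acid (2 equiv)
Product: 10 (E)-3-(4-methoxy-5-methyl-6-oxo-6H-pyran-2-yl)but-2-enoic anhydride (E,E)
Conditions: DCC (1 equiv per 2 equiv of 9), CH2Cl2, 0 °C to rt; filtration
Reagents that add atoms: none
Why: Carbodiimide dehydration: with half an equivalent of DCC the activated acid is intercepted by a second molecule of acid to give the symmetrical anhydride, and the urea is removed by filtration without aqueous work-up.

Step 8
Reactants: 10 (E)-3-(4-methoxy-5-methyl-6-oxo-6H-pyran-2-yl)but-2-enoic anhydride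
Product: 12 (1R,5S,6R,7S)-6,7-dimethyl-6,7-bis(4-methoxy-5-methyl-6-oxo-6H-pyran-2-yl)-3-oxabicyclo[3.2.0]heptane-2,4-dione (meso), via triplet 1,4-diradical 11 (not isolated)
Conditions: [Ir(dF(CF3)ppy)2(dtbbpy)]PF6 (1 mol%), blue LEDs (450 nm), dry degassed CH2Cl2 (2 mM), rt
Reagents that add atoms: none
Why: Proposed new method: triplet energy transfer from the excited iridium complex to one pyranyl-enoate arm of 10 gives an alkene triplet whose α-carbon adds to the α-carbon of the other arm (5-exo-trig, rule of five for a 1,6-diene), closing the five-membered anhydride ring and leaving diradical 11 with two tertiary, pyranone-conjugated β-radicals, which after intersystem crossing combine to close the cyclobutane (1,4-diradical recombination), so that the Cα–Cα and Cβ–Cβ bonds form in one operation. The closest known reaction types are the sensitised intramolecular [2+2] photocycloadditions of tethered bis-cinnamates, of diacryloyl imides to 3-azabicyclo[3.2.0]heptane-2,4-diones and of other 1,6-dienes; the untested elements are an open carboxylic anhydride as the three-atom tether and the formation of two vicinal quaternary carbons. Head-to-head regiochemistry is fixed by the C(=O)–O–C(=O) tether, and the bridgehead centres C1 and C5 can only end cis, because a trans-disposed diradical cannot reach a bicyclo[3.2.0] ring and fragments back to 10. At C6 and C7 each radical centre should close with the small methyl group on the concave (endo) face next to the anhydride carbonyl and the flat pyranone on the convex (exo) face, which gives the mirror-symmetric isomer 12 whatever E/Z scrambling the sensitiser causes beforehand. No absolute control is needed because 12 is meso. Chemoselectivity rests on the sensitiser energy, which should suffice for the extended pyranyl-enoate chromophore but not for the isolated pyranones of 12, and on high dilution, which disfavours intermolecular dimers.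

Step 9
Reactants: 12 meso anhydride
Product: 13 (1S,2R,3S,4R)-2-(methoxycarbonyl)-3,4-dimethyl-3,4-bis(4-methoxy-5-methyl-6-oxo-6H-pyran-2-yl)cyclobutane-1-carboxylic acid (target)
Conditions: quinidine (1.1 equiv), MeOH (3 equiv), toluene, −55 °C; then cold aq. HCl wash
Reagents that add atoms: methanol, CO
Why: Cinchona-alkaloid-mediated desymmetrising methanolysis of a meso cyclic anhydride: the quinuclidine nitrogen activates methanol as a general base and the alkaloid distinguishes the two enantiotopic carbonyls, so methanol should open the carbonyl on the (R)-configured bridgehead from the exo face (bridgehead-hydrogen side, remote from the quaternary carbons), which turns the four relative stereocentres into one enantiomer without touching any of them.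

Compound list
1 | butane-2,3-dione | CC(=O)C(C)=O | starting material
2 | tert-butyl (triphenyl-λ5-phosphanylidene)acetate | CC(C)(C)OC(=O)C=P(c1ccccc1)(c1ccccc1)c1ccccc1 | starting material
3 | tert-butyl (E)-3-methyl-4-oxopent-2-enoate | CC(=O)/C(C)=C/C(=O)OC(C)(C)C | intermediate
4 | tert-butyl (E)-3-methyl-4-[(trimethylsilyl)oxy]penta-2,4-dienoate | C=C(O[Si](C)(C)C)/C(C)=C/C(=O)OC(C)(C)C | intermediate
5 | methylmalonic acid | CC(C(=O)O)C(=O)O | starting material
6 | methylmalonyl dichloride | CC(C(=O)Cl)C(=O)Cl | intermediate
7 | tert-butyl (E)-3-(4-hydroxy-5-methyl-6-oxo-6H-pyran-2-yl)but-2-enoate | CC(C)(C)OC(=O)/C=C(\C)c1cc(O)c(C)c(=O)o1 | intermediate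
8 | tert-butyl (E)-3-(4-methoxy-5-methyl-6-oxo-6H-pyran-2-yl)but-2-enoate | CC(C)(C)OC(=O)/C=C(\C)c1cc(OC)c(C)c(=O)o1 | intermediate
9 | (E)-3-(4-methoxy-5-methyl-6-oxo-6H-pyran-2-yl)but-2-enoic acid | OC(=O)/C=C(\C)c1cc(OC)c(C)c(=O)o1 | intermediate
10 | (E)-3-(4-methoxy-5-methyl-6-oxo-6H-pyran-2-yl)but-2-enoic anhydride (E,E) | O=C(/C=C(\C)c1cc(OC)c(C)c(=O)o1)OC(=O)/C=C(\C)c1cc(OC)c(C)c(=O)o1 | intermediate
11 | triplet 1,4-diradical: cis-3,4-disubstituted succinic anhydride carrying a 1-(4-methoxy-5-methyl-6-oxo-6H-pyran-2-yl)ethyl radical on each ring CH | O=C1OC(=O)[C@@H]([C](C)c2cc(OC)c(C)c(=O)o2)[C@H]1[C](C)c3cc(OC)c(C)c(=O)o3 | intermediate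
12 | (1R,5S,6R,7S)-6,7-dimethyl-6,7-bis(4-methoxy-5-methyl-6-oxo-6H-pyran-2-yl)-3-oxabicyclo[3.2.0]heptane-2,4-dione (meso; methyls endo, pyranones exo) | O=C1OC(=O)[C@@H]2[C@H]1[C@@](C)(c3cc(OC)c(C)c(=O)o3)[C@@]2(C)c4cc(OC)c(C)c(=O)o4 | intermediate
13 | (1S,2R,3S,4R)-2-(methoxycarbonyl)-3,4-dimethyl-3,4-bis(4-methoxy-5-methyl-6-oxo-6H-pyran-2-yl)cyclobutane-1-carboxylic acid | COC(=O)[C@@H]1[C@H](C(=O)O)[C@@](C)(c2cc(OC)c(C)c(=O)o2)[C@@]1(C)c1cc(OC)c(C)c(=O)o1 | target

Total step count: 9. Longest linear sequence: 8 (steps 1, 2, 4, 5, 6, 7, 8, 9).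

Steps most likely to fail

Step 8. The open anhydride may populate the folded, reactive conformer too rarely. Unproductive E/Z isomerisation, intermolecular dimerisation or closure with one pyranone on the endo face could then take over. The fallback uses the known covalent-template photodimerisation of cinnamic-type acids; it sets out from 9 and returns at 12. Acid 9 is esterified twice with naphthalene-1,8-diol (EDC·HCl, DMAP, CH2Cl2) to the peri-diester naphthalene-1,8-diyl bis[(E)-3-(4-methoxy-5-methyl-6-oxo-6H-pyran-2-yl)but-2-enoate] F1, in which the rigid peri positions hold the two enoate arms parallel and head-to-head. Irradiation (365 nm LEDs, crystalline film or dilute solution) should give the template-bound meso cyclobutane diester F2. The two activated aryl esters are cleaved with LiOH in THF/H2O at 0 °C to the meso diacid (1R,2S,3R,4S)-3,4-dimethyl-3,4-bis(4-methoxy-5-methyl-6-oxo-6H-pyran-2-yl)cyclobutane-1,2-dicarboxylic acid F3. Warm Ac2O then dehydrates F3 to 12.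

Step 4. The ester-deactivated silyloxydiene may be acylated sluggishly, and the hydrogen chloride released may desilylate 4 or erode the tert-butyl ester before ring closure. The fallback replaces the one-pot double acylation by a stepwise Claisen acylation and lactonisation; it sets out from 3 and returns at 7. The lithium enolate of 3 (LiHMDS, 2 equiv, THF, −78 °C) is C-acylated with ethyl 3-chloro-2-methyl-3-oxopropanoate to the diketo diester 8-tert-butyl 1-ethyl (E)-2,6-dimethyl-3,5-dioxooct-6-enedioate F4. DBU in refluxing toluene then closes F4 to 7 under acid-free conditions.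

Step 9. The bulky quaternary carbons or poor solubility at low temperature may blunt the discrimination of the enantiotopic carbonyls, or the sense may differ from that of the simple models. The fallback uses a stoichiometric chiral alcohol with physical separation and an ester switch; it sets out from 12 and returns at 13. Anhydride 12 is opened with (R)-1-(naphthalen-1-yl)ethanol (DMAP, Et3N, CH2Cl2) and the two diastereomeric half esters are separated by chromatography or crystallisation. The isomer with the free acid on the ring carbon that bears the methyl ester in 13, the (R)-1-(naphthalen-1-yl)ethyl half ester F5, is methylated with TMSCHN2 to the mixed methyl (R)-1-(naphthalen-1-yl)ethyl diester F6. Ionic hydrogenolysis of the secondary benzylic ester (TFA, Et3SiH, CH2Cl2) then releases 13.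

Further compounds
F1 | step 8 | naphthalene-1,8-diyl bis[(E)-3-(4-methoxy-5-methyl-6-oxo-6H-pyran-2-yl)but-2-enoate] | O=C(/C=C(\C)c1cc(OC)c(C)c(=O)o1)Oc1cccc2cccc(OC(=O)/C=C(\C)c3cc(OC)c(C)c(=O)o3)c12
F2 | step 8 | naphthalene-1,8-diyl (1R,2S,3R,4S)-3,4-dimethyl-3,4-bis(4-methoxy-5-methyl-6-oxo-6H-pyran-2-yl)cyclobutane-1,2-dicarboxylate (cyclic, meso) | O=C1Oc2cccc3cccc(c23)OC(=O)[C@@H]4[C@H]1[C@@](C)(c5cc(OC)c(C)c(=O)o5)[C@@]4(C)c6cc(OC)c(C)c(=O)o6
F3 | step 8 | (1R,2S,3R,4S)-3,4-dimethyl-3,4-bis(4-methoxy-5-methyl-6-oxo-6H-pyran-2-yl)cyclobutane-1,2-dicarboxylic acid (meso) | OC(=O)[C@@H]1[C@H](C(=O)O)[C@@](C)(c2cc(OC)c(C)c(=O)o2)[C@@]1(C)c1cc(OC)c(C)c(=O)o1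
F4 | step 4 | 8-tert-butyl 1-ethyl (E)-2,6-dimethyl-3,5-dioxooct-6-enedioate | CCOC(=O)C(C)C(=O)CC(=O)/C(C)=C/C(=O)OC(C)(C)C
F5 | step 9 | half ester of F3 with (R)-1-(naphthalen-1-yl)ethanol, free acid on the (R)-configured ring CH | OC(=O)[C@@H]1[C@H](C(=O)O[C@H](C)c2cccc3ccccc23)[C@@](C)(c2cc(OC)c(C)c(=O)o2)[C@@]1(C)c1cc(OC)c(C)c(=O)o1
F6 | step 9 | methyl (R)-1-(naphthalen-1-yl)ethyl mixed diester of F3, methyl ester on the (R)-configured ring CH | COC(=O)[C@@H]1[C@H](C(=O)O[C@H](C)c2cccc3ccccc23)[C@@](C)(c2cc(OC)c(C)c(=O)o2)[C@@]1(C)c1cc(OC)c(C)c(=O)o1
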